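The quinone ring (numbered C1=O between C2–OMe and the chain-bearing C6, C4=O opposite) is cut at the two bonds that tie its C5=C6 edge to the carbonyl carbons C4 and C1. That edge is a terminal alkyne that already holds the (R)-acetate. C4, C3 and C2 with its methoxy group come from a methoxy(2-methoxyvinyl)carbene complex of chromium, and C1 is one of its CO ligands. A Dötz benzannulation joins the three in one operation, exploiting the para relation of the C1 and C4 oxygens and the size bias of the terminal alkyne. Oxidative work-up should give the quinone directly. The stereocentre is bought with (R)-epichlorohydrin.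

Key step: step 6

Assumption: complex 6 is drawn as the (E) enol ether, but either alkene geometry should serve in step 6 because C2 ends as an aromatic carbon.

Step 1
Reactants: 1 hexacarbonylchromium Cr(CO)6; 2 lithium (trimethylsilyl)acetylide
Product: 4 pentacarbonyl[1-methoxy-3-(trimethylsilyl)prop-2-yn-1-ylidene]chromium, via lithium acylchromate 3 (not isolated)
Conditions: THF, −78 °C to 0 °C; then Me3OBF4, CH2Cl2, 0 °C
Reagents that add atoms: trimethyloxonium tetrafluoroborate Me3OBF4, C[O+](C)C.F[B-](F)(F)F
Why: Acylmetalate route to alkoxycarbene complexes: the acetylide adds to a CO ligand of Cr(CO)6 and the hard oxonium salt alkylates the resulting acylchromate 3 on oxygen.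

Step 2
Reactants: 4 pentacarbonyl[1-methoxy-3-(trimethylsilyl)prop-2-yn-1-ylidene]chromium
Product: 6 pentacarbonyl[(2E)-1,3-dimethoxyprop-2-en-1-ylidene]chromium, via ethynylcarbene complex 5 (not isolated)
Conditions: MeOH, NaOMe (10 mol %), THF, −40 °C to 0 °C
Reagents that add atoms: methanol, CO
Why: The carbene group makes the alkyne a strong Michael acceptor and activates its C–Si bond, so catalytic methoxide should desilylate 4 to ethynyl complex 5 and methanol should then add to its terminal carbon (conjugate addition of an alcohol to an alkynylcarbene complex), giving the push–pull enol ether as the more stable (E) isomer.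

Step 3
Reactants: 7 (R)-epichlorohydrin; 8 dodecylmagnesium bromide
Product: 9 (R)-1-chloropentadecan-2-ol
Conditions: CuI (5 mol %), THF, −40 °C to −10 °C; then H2O
Reagents that add atoms: none
Why: Copper-catalysed Grignard opening of the epoxide at its unsubstituted CH2 carbon (SN2) is faster than displacement of chloride, so the stereocentre of 7 is carried over unchanged as (R).

Step 4
Reactants: 9 (R)-1-chloropentadecan-2-ol
Product: 11 (R)-heptadec-1-yn-4-ol, via epoxide 10 (not isolated)
Conditions: LiC≡CH·H2NCH2CH2NH2 (3 equiv), DMSO, 0 °C to rt; then H2O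
Reagents that add atoms: lithium acetylide ethylenediamine complex, [Li+].[C-]#C.NCCN
Why: Acetylide first acts as base so that the alkoxide closes epoxide 10 by intramolecular Williamson displacement of chloride, and a second equivalent opens 10 at the terminal carbon (SN2 alkynylation), so no bond to the carbinol carbon is broken and it stays (R).

Step 5
Reactants: 11 (R)-heptadec-1-yn-4-ol
Product: 12 (R)-heptadec-1-yn-4-yl acetate
Conditions: Ac2O, pyridine, DMAP (cat.), CH2Cl2, rt
Reagents that add atoms: acetic anhydride, CC(=O)OC(C)=O
Why: DMAP-catalysed O-acylation of the secondary alcohol leaves the C–O bond of the stereocentre and the terminal alkyne untouched.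

Step 6
Reactants: 6 pentacarbonyl[(2E)-1,3-dimethoxyprop-2-en-1-ylidene]chromium; 12 (R)-heptadec-1-yn-4-yl acetate
Product: 15 target, via arene Cr(CO)3 complex 13 (not isolated), via phenol 14 (not isolated)
Conditions: THF, 65 °C, Ar; then (NH4)2Ce(NO3)6, MeCN–H2O, 0 °C
Reagents that add atoms: water, O
Why: Thermal loss of one CO from 6 lets alkyne 12 bind and insert into the Cr=C bond with its unsubstituted terminus, which forms the C5–C4 bond, and CO insertion at the new carbene carbon gives a chromium-bound dienylketene whose ketene carbon is C1, now bonded to the chain-bearing C6. The six-membered ring is then closed by 6π electrocyclisation (C1 to C2) and tautomerisation, giving phenol 14 as its Cr(CO)3 complex 13, which (NH4)2Ce(NO3)6 should decomplex and oxidatively demethylate to the p-quinone, the C4 oxygen coming from water. The closest known reaction type is the Dötz benzannulation of alkenyl(methoxy)carbene complexes of zerovalent chromium with terminal alkynes followed by oxidative work-up. No stereocentre is formed, and the (R) acetate, two carbons away from the reacting alkyne, cannot epimerise under neutral thermal or acidic oxidative conditions. The step needs regioselective insertion (chain next to the CO-derived C1), and this is secured by the terminal alkyne, whose H versus CH2R size difference directs insertion in this reaction class. It also needs CO insertion to outrun direct five-ring closure; the β substituent here is only an oxygen donor, no stronger than the methoxy on the carbene carbon and comparable to that in 3-furylcarbene complexes, which benzannulate normally, and THF at moderate temperature favours the phenol pathway.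

Compound list
1 | hexacarbonylchromium, Cr(CO)6 | O=C=[Cr](=C=O)(=C=O)(=C=O)(=C=O)=C=O | starting material
2 | lithium (trimethylsilyl)acetylide | [Li+].[C-]#C[Si](C)(C)C | starting material
3 | lithium pentacarbonyl[1-oxido-3-(trimethylsilyl)prop-2-yn-1-ylidene]chromate | [Li+].[O-]C(C#C[Si](C)(C)C)=[Cr](=C=O)(=C=O)(=C=O)(=C=O)=C=O | intermediate
4 | pentacarbonyl[1-methoxy-3-(trimethylsilyl)prop-2-yn-1-ylidene]chromium | COC(C#C[Si](C)(C)C)=[Cr](=C=O)(=C=O)(=C=O)(=C=O)=C=O | intermediate
5 | pentacarbonyl(1-methoxyprop-2-yn-1-ylidene)chromium | COC(C#C)=[Cr](=C=O)(=C=O)(=C=O)(=C=O)=C=O | intermediate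
6 | pentacarbonyl[(2E)-1,3-dimethoxyprop-2-en-1-ylidene]chromium | CO/C=C/C(OC)=[Cr](=C=O)(=C=O)(=C=O)(=C=O)=C=O | intermediate
7 | (R)-epichlorohydrin, (R)-2-(chloromethyl)oxirane | ClC[C@H]1CO1 | starting material
8 | dodecylmagnesium bromide | CCCCCCCCCCCC[Mg]Br | starting material
9 | (R)-1-chloropentadecan-2-ol | CCCCCCCCCCCCC[C@@H](O)CCl | intermediate
10 | (R)-2-tridecyloxirane, (R)-1,2-epoxypentadecane | CCCCCCCCCCCCC[C@@H]1CO1 | intermediate
11 | (R)-heptadec-1-yn-4-ol | CCCCCCCCCCCCC[C@H](CC#C)O | intermediate
12 | (R)-heptadec-1-yn-4-yl acetate | CCCCCCCCCCCCC[C@H](CC#C)OC(C)=O | intermediate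
13 | tricarbonyl(η6-arene)chromium complex of phenol 14 (π-complex, written as arene ligand plus Cr(CO)3 fragment) | CCCCCCCCCCCCC[C@H](Cc1cc(OC)cc(OC)c1O)OC(C)=O.O=C=[Cr](=C=O)=C=O | intermediate
14 | (2R)-1-(2-hydroxy-3,5-dimethoxyphenyl)pentadecan-2-yl acetate | CCCCCCCCCCCCC[C@H](Cc1cc(OC)cc(OC)c1O)OC(C)=O | intermediate
15 | (2R)-1-(5-methoxy-3,6-dioxocyclohexa-1,4-dien-1-yl)pentadecan-2-yl acetate | CCCCCCCCCCCCC[C@H](CC1=CC(=O)C=C(OC)C1=O)OC(C)=O | target

Total step count: 6 steps.
Longest linear sequence: 4 steps (steps 3, 4, 5 and 6); the carbene branch (steps 1 and 2) joins at step 6.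

Steps most likely to fail

Step 6. After alkyne insertion the donor-substituted vinylcarbene may cyclise before CO insertion, giving a five-membered ring instead of the phenol. A second alkyne may also insert. CO loss from the push–pull carbene may be slow enough that 6 decomposes first. The fallback gives up the annulation and builds the chain on a ready-made arene. It sets out from 9, which NaOH in Et2O–H2O should close to isolated epoxide 10. 3,5-Dimethoxyphenylmagnesium chloride with CuI (10 mol %) in THF at −30 °C should open 10 at the terminal carbon to (R)-1-(3,5-dimethoxyphenyl)pentadecan-2-ol F1. NaSEt in DMF at 140 °C should remove one methyl ether to give (R)-3-(2-hydroxypentadecyl)-5-methoxyphenol F2. (KSO3)2NO in KH2PO4-buffered acetone–water should oxidise F2 para to the hydroxyl to (R)-2-(2-hydroxypentadecyl)-6-methoxy-1,4-benzoquinone F3. Ac2O and pyridine then acetylate F3, and the route is rejoined at 15.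

Step 2. Methoxide may attack the carbene carbon or a CO ligand and degrade the complex, and the desilylated ethynyl complex 5 may oligomerise before methanol adds. The fallback makes the enol ether carbon skeleton first and the carbene last. It sets out from 1, which sodium naphthalenide in THF at −78 °C should reduce to disodium pentacarbonylchromate Na2Cr(CO)5 F4. Acylation of F4 with (E)-3-methoxyacryloyl chloride F5 (from commercial (E)-3-methoxyacrylic acid and (COCl)2 with cat. DMF) should give sodium pentacarbonyl[(2E)-3-methoxy-1-oxidoprop-2-en-1-ylidene]chromate F6. Me3OBF4 in CH2Cl2 at 0 °C should methylate F6 on oxygen, and the route is rejoined at 6.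

Step 4. Ring closure to the epoxide may be incomplete, and the excess of strongly basic acetylide and amine in DMSO may isomerise the terminal alkyne or cause elimination. The fallback separates the two events and opens the epoxide under Lewis-acid assistance. It sets out from 9, which NaOH in Et2O–H2O should close to isolated epoxide 10. Lithium (trimethylsilyl)acetylide 2 with BF3·OEt2 in THF at −78 °C should open 10 at the terminal carbon to (R)-1-(trimethylsilyl)heptadec-1-yn-4-ol F7. K2CO3 in MeOH removes the silyl group, and the route is rejoined at 11.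

Further compounds
F1 | step 6 | (R)-1-(3,5-dimethoxyphenyl)pentadecan-2-ol | CCCCCCCCCCCCC[C@H](Cc1cc(OC)cc(OC)c1)O
F2 | step 6 | (R)-3-(2-hydroxypentadecyl)-5-methoxyphenol | CCCCCCCCCCCCC[C@H](Cc1cc(O)cc(OC)c1)O
F3 | step 6 | (R)-2-(2-hydroxypentadecyl)-6-methoxy-1,4-benzoquinone | CCCCCCCCCCCCC[C@H](CC1=CC(=O)C=C(OC)C1=O)O
F4 | step 2 | disodium pentacarbonylchromate, Na2Cr(CO)5 | [Na+].[Na+].O=C=[Cr-2](=C=O)(=C=O)(=C=O)=C=O
F5 | step 2 | (E)-3-methoxyacryloyl chloride | CO/C=C/C(Cl)=O
F6 | step 2 | sodium pentacarbonyl[(2E)-3-methoxy-1-oxidoprop-2-en-1-ylidene]chromate | [Na+].CO/C=C/C([O-])=[Cr](=C=O)(=C=O)(=C=O)(=C=O)=C=O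
F7 | step 4 | (R)-1-(trimethylsilyl)heptadec-1-yn-4-ol | CCCCCCCCCCCCC[C@H](CC#C[Si](C)(C)C)O
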